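No constant is given for this flask, so read one from the runs. A single-handed catalyst converts a racemic substrate while solid reagent dissolves, and the runs show substrates only.

| flask | left-handed substrate | right-handed substrate | solid reagent | catalyst | remark | time |
|---|---|---|---|---|---|---|
| south | 20 mM | 20 mM | 28 mM | 1.4 mM | run made earlier |  |
| north-west | 20 mM | 20 mM | 44 mM | 1.4 mM | run made earlier |  |
| flask | 20 mM | 20 mM | 20.0 mM | 1.4 mM |  | 3.0 min |

- south (time / min: left-handed substrate / %, right-handed substrate / %): 0.667: 44.2, 46.1; 1.33: 37.2, 40.0; 2.00: 30.8, 33.9; 3.00: 22.8, 25.8; 4.00: 17.6, 19.5
- north-west (time / min: left-handed substrate / %, right-handed substrate / %): 0.333: 47.9, 48.1; 0.833: 41.9, 44.7; 1.50: 35.3, 38.6; 2.50: 26.7, 29.5; 4.00: 16.4, 18.5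

(each reading ± 0.3 percentage points)

- catalyst is single-handed; left-handed substrate and right-handed substrate are mirror images of each other, charged as a racemate, each of them at the stated concentration
- given per volume of solution although it is solid: solid reagent
- at the start none of the solid reagent is in solution
- an excess is the difference of the two amounts in percent of their sum
- an excess is below zero if the other one leads

- part of the left-handed substrate and right-handed substrate charged together that has reacted at 3.0 min
- excess of left-handed product over right-handed product in the product at 3.0 min
- excess of right-handed substrate over left-handed substrate among what is left of the two at 3.0 min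

Take the gap, [right-handed substrate] minus [left-handed substrate]. A first guess for eP is gap over conversion, which gives 5.84% in the south run at 3.00 min. Reject it: in the north-west run the gap falls from 3.3 percentage points at 1.50 min to 2.1 points at 4.00 min while conversion climbs. Read this fall, itself a reading with scatter 0.3 points on each substrate, as a sign that the substrates interconvert; the product gap then exceeds the substrate gap.

Use the early slope instead. Between the first two north-west readings the gap gains 2.6 points while conversion gains 9.4 points. Call the ratio the first excess, E, the excess of product formed while the substrates are still nearly equal: 27.7%, a selectivity factor of 1.77. Doubt it, since four readings with scatter 0.3 points carry it, so it is a rough reading.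

If each substrate reacts in proportion to its own concentration, product forming at any moment carries about E minus the eS of that moment. The south run at 3.00 min reads eS as 6.17%. Take 3.09% as the mean along the run of the asked flask, so eP in that flask is near 24.6%. Assuming one reagent per substrate, c in the asked flask is at most 50.0%; expect eS below the south reading, with less solid reagent in that flask.

The forecast gives 45.5%, 16% and 5.7%, with an eP below mine, and grants that “selectivity drift can't be excluded”.

The flask gives eP 24.1%, with c 45.9% and eS 3.65%.

    partner + catalyst + left-handed substrate → catalyst + left-handed product (k = 1100 /M²/s)
    partner + catalyst + right-handed substrate → catalyst + right-handed product (k = 630 /M²/s)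
    left-handed substrate ⇌ right-handed substrate (k = 0.0110 /s)
    solid reagent ⇌ partner, rate k4*(cs4 - [partner]) while solid is left; crystals form when [partner] > cs4 (solubility = 9.60 mM, k = 0.0280 /s)
    catalyst ⇌ dormant form (K = 0.310, k = 0.0190 /s)

In the flask at 0.903 min the path to left-handed product uses left-handed substrate more slowly than the forward step of its interconversion, at 0.45 of that rate. E less half the final eS gives 25.9% for the flask. For the neighbour with 34 mM of solid reagent, whose eS is 5.77%, it gives 24.8%, and that flask shows 23.7%.

The runs come from a simulation for substances that don't exist; noise was put on by code.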